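**Retrosynthetic overview**
1. 26 ⇒ hydroxy Weinreb amide 22 + (Z)-silyloxy acid 6: the C10–O ester bond is made last (Yamaguchi); CHO comes from the Weinreb amide, CO2H and the two OH groups are freed by acid; 6 comes from acetylide alkylation and cis-semihydrogenation.
2. 22 ⇒ γ-lactone 20 (C12→O–C10). C13 and the exo H-5 (trans A/C fusion) come from a formaldehyde ene reaction and an OH-directed hydrogenation on a C5=C6 olefin.
3. Tricycle 15 ⇒ phenol 14 carrying a pent-3-ynyl chain and a free acid: one oxidative dearomatization cascade (alkyne [5+2], then lactonization) forms ring C, ring A and the C10–O bond; C15 is added by carbonylation of the vinyl bromide and the C11 carbonyl is removed.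
4. 14 ⇒ arylacetic acid 7 + 5-iodopent-2-yne 11 by enantioselective enediolate alkylation, which sets C2; C2 then relays to all other centres.
5. Ring order: ring B (the arene of 7) → ring C → ring A → lactone ring (all three in step 7); the lactone is reopened in step 13.

Assumption: the SMILES is taken literally, i.e. (1R,2S,5S,6S,7S,10S) in cedrane locants: H-5, C-13 and O-10 lie on the face turned to the C-11 bridge (exo), C-4 and C-14 are endo (rings A/C trans-fused), and C-12 is cis to C-10.

Locants used in names: C1 quaternary bridgehead; C2–C4 ring C; C5–C6 two-carbon bridge (C13 exo and C14 endo on C6); C7 bridgehead; C8=C9–C10 three-carbon bridge (C15 on C8); C11 one-carbon bridge; C12 on C2. Ring A = C1,C5,C6,C7,C11; ring B = C1,C10,C9,C8,C7,C11; ring C = C1–C5.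

**Route**

Step 1
Reactants: 1 oct-7-yn-1-ol
Product: 2 tert-butyldimethyl(oct-7-yn-1-yloxy)silane
Conditions: TBSCl, imidazole, DMF, rt
Reagents that add atoms: tert-butyldimethylsilyl chloride, CC(C)(C)[Si](C)(C)Cl
Why: Imidazole-mediated silyl ether formation masks the primary alcohol so that only the alkyne C–H is lithiated in step 2; no stereocenter.

Step 2
Reactants: 2 tert-butyldimethyl(oct-7-yn-1-yloxy)silane; 3 8-bromooctanoic acid
Product: 5 16-[(tert-butyldimethylsilyl)oxy]hexadec-9-ynoic acid, via lithium acetylide 4 (not isolated)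
Conditions: 2 (2.2 equiv), n-BuLi, THF/DMPU, −78 → 0 °C; then 3, 0 °C → rt; aq. HCl
Reagents that add atoms: none
Why: Acetylide alkylation (SN2) of the ω-bromo carboxylate joins C1–C8 to C9–C16 and places the triple bond at C9; no stereocenter.

Step 3
Reactants: 5 16-[(tert-butyldimethylsilyl)oxy]hexadec-9-ynoic acid
Product: 6 (9Z)-16-[(tert-butyldimethylsilyl)oxy]hexadec-9-enoic acid
Conditions: H2 (1 atm), Pd/CaCO3 poisoned with Pb(OAc)2, quinoline, EtOAc, rt
Reagents that add atoms: none
Why: Lindlar-type semihydrogenation delivers both hydrogens syn from the poisoned palladium surface, which sets the 9Z double bond and stops at the alkene.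

Step 4
Reactants: 7 2-(4-bromo-2-hydroxyphenyl)acetic acid
Product: 9 2-[4-bromo-2-(triisopropylsilyloxy)phenyl]acetic acid, via bis-silylated ester 8 (not isolated)
Conditions: TIPSCl (2.2 equiv), imidazole, DMF, rt; then THF/H2O/AcOH, rt
Reagents that add atoms: triisopropylsilyl chloride, CC(C)[Si](Cl)(C(C)C)C(C)C
Why: Silylation of phenol and acid followed by selective hydrolysis of the labile silyl ester leaves the robust aryl silyl ether, which blocks the phenoxide during enediolate formation; no stereocenter.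

Step 5
Reactants: 10 pent-3-yn-1-ol
Product: 11 5-iodopent-2-yne
Conditions: I2, PPh3, imidazole, CH2Cl2, 0 °C → rt
Reagents that add atoms: iodine, II
Why: Appel-type iodination converts the primary alcohol into the iodide by SN2 without touching the internal alkyne; no stereocenter.

Step 6
Reactants: 9 2-[4-bromo-2-(triisopropylsilyloxy)phenyl]acetic acid; 11 5-iodopent-2-yne
Product: 13 (2S)-2-[4-bromo-2-(triisopropylsilyloxy)phenyl]hept-5-ynoic acid, via dilithium enediolate 12 (not isolated)
Conditions: Koga-type C2-symmetric tetramine N1,N3-bis[1-phenyl-2-(piperidin-1-yl)ethyl]propane-1,3-diamine (enantiomer chosen to give 2S; 1.05 equiv, recovered), n-BuLi (4 equiv), THF, 0 °C; 9; then 11, −78 °C; aq. HCl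
Reagents that add atoms: none
Why: Enantioselective enediolate alkylation with a chiral lithium amide as traceless auxiliary, in which the mixed aggregate of enediolate and chiral amide shields one enolate face so that the primary iodide enters to give the 2S acid, the centre that later controls all others.

Step 7
Reactants: 13 (2S)-2-[4-bromo-2-(triisopropylsilyloxy)phenyl]hept-5-ynoic acid
Product: 15 8-bromo-11-oxo-13,15-dinorcedra-5,8-dien-12,10-olide, via phenol acid 14 (not isolated)
Conditions: n-Bu4NF, THF, 0 °C; AcOH; then PhI(OAc)2, (CF3)2CHOH, −20 → 0 °C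
Reagents that add atoms: none
Why: Proposed new method: an oxidative-dearomatization-induced [5+2] cascade with an alkyne as the two-carbon partner and an internal carboxylate as terminator, in which the phenoxonium ion made by the trivalent iodine oxidant is attacked at C1 by the alkyne (5-exo, ring C), the vinyl cation at C6 closes on C7 (ring A, bicyclo[3.2.1] core) and the 2-bromoallyl cation is captured at C10 by the C12 carboxylate, allylic 1,3-strain at the 2S benzylic centre (H-2 eclipsing the aryl C–O bond) fixing the face of attack and hence C1 and C7 while the γ-lactone geometry forces the C10–O bond cis to C12 and syn to C11; the closest known reaction type is the phenol dearomatization/intramolecular [5+2] cascade with an alkene partner and acetate capture used for cedranoids.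

Step 8
Reactants: 15 8-bromo-11-oxo-13,15-dinorcedra-5,8-dien-12,10-olide
Product: 17 8-bromo-13,15-dinorcedra-5,8-dien-12,10-olide, via tosylhydrazone 16 (not isolated)
Conditions: TsNHNH2, EtOH, 60 °C; then catecholborane, CHCl3, 0 °C; NaOAc·3H2O, reflux
Reagents that add atoms: none
Why: Tosylhydrazone formation at the strained, non-enolizable bridging ketone and catecholborane reduction (Kabalka-type deoxygenation through a diazene that loses N2 and sulfinate) give the C11 methylene without touching lactone, vinyl bromide or alkene; no new stereocenter.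

Step 9
Reactants: 17 8-bromo-13,15-dinorcedra-5,8-dien-12,10-olide
Product: 18 tert-butyl 13-norcedra-5,8-dien-12,10-olid-15-oate
Conditions: Pd(OAc)2 (5 mol %), Xantphos, CO (3 bar), t-BuOH/toluene, Et3N, 80 °C
Reagents that add atoms: carbon monoxide, [C-]#[O+]; tert-butanol, CC(C)(C)O
Why: Palladium-catalysed alkoxycarbonylation, in which zerovalent palladium inserts into the vinyl C–Br bond faster than it ionizes the hindered allylic lactone, CO inserts and tert-butanol captures the acyl palladium to install C15 as the tert-butyl ester; no new stereocenter.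

Step 10
Reactants: 18 tert-butyl 13-norcedra-5,8-dien-12,10-olid-15-oate
Product: 19 tert-butyl 13-hydroxycedra-4,8-dien-12,10-olid-15-oate
Conditions: (CH2O)n, Me2AlCl, CH2Cl2, −78 → 0 °C
Reagents that add atoms: formaldehyde (as paraformaldehyde), C=O
Why: Lewis-acid-promoted carbonyl-ene reaction in which formaldehyde adds to the less hindered C6 of the tetrasubstituted alkene from the face syn to C11 (the endo face is covered by the three-carbon bridge) while H-4 is transferred, which sets C6 with C13 exo and C14 endo and moves the double bond to C4=C5.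

Step 11
Reactants: 19 tert-butyl 13-hydroxycedra-4,8-dien-12,10-olid-15-oate
Product: 20 tert-butyl 13-hydroxycedr-8-en-12,10-olid-15-oate (H-5 exo)
Conditions: H2 (1 atm), [Ir(cod)(PCy3)(py)]PF6 (10 mol %), CH2Cl2, 0 °C → rt
Reagents that add atoms: none
Why: Hydroxyl-directed homogeneous hydrogenation in which the cationic iridium catalyst binds the homoallylic C13–OH and delivers H2 to C4=C5 from the same exo face, which sets H-5 syn to C11 and thereby the strained trans fusion of rings A and C under kinetic control while the trisubstituted enoate is left.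

Step 12
Reactants: 20 tert-butyl 13-hydroxycedr-8-en-12,10-olid-15-oate
Product: 21 tert-butyl 13-[(tert-butyldimethylsilyl)oxy]cedr-8-en-12,10-olid-15-oate
Conditions: TBSCl, imidazole, DMF, rt
Reagents that add atoms: tert-butyldimethylsilyl chloride, CC(C)(C)[Si](C)(C)Cl
Why: Silylation of the neopentyl primary alcohol ensures that only the C10 hydroxyl is acylated later; no stereocenter.

Step 13
Reactants: 21 tert-butyl 13-[(tert-butyldimethylsilyl)oxy]cedr-8-en-12,10-olid-15-oate
Product: 22 tert-butyl 13-[(tert-butyldimethylsilyl)oxy]-10-hydroxy-12-[methoxy(methyl)amino]-12-oxocedr-8-en-15-oate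
Conditions: MeNH(OMe)·HCl, AlMe3, CH2Cl2, 0 °C → rt; used at once
Reagents that add atoms: N,O-dimethylhydroxylamine hydrochloride, CNOC.Cl
Why: Weinreb aminolysis with the aluminium amide opens the strained γ-lactone chemoselectively (the tert-butyl enoate is inert) by acyl C–O cleavage, so C10 keeps its configuration, its hydroxyl is freed and C12 is fixed in a form that can be reduced to CHO.

Step 14
Reactants: 22 tert-butyl 13-[(tert-butyldimethylsilyl)oxy]-10-hydroxy-12-[methoxy(methyl)amino]-12-oxocedr-8-en-15-oate; 6 (9Z)-16-[(tert-butyldimethylsilyl)oxy]hexadec-9-enoic acid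
Product: 24 tert-butyl 10-{[(9Z)-16-[(tert-butyldimethylsilyl)oxy]hexadec-9-enoyl]oxy}-13-[(tert-butyldimethylsilyl)oxy]-12-[methoxy(methyl)amino]-12-oxocedr-8-en-15-oate, via mixed anhydride 23 (not isolated)
Conditions: 6, 2,4,6-Cl3C6H2COCl, Et3N, THF, rt; then 22, DMAP, toluene, rt
Reagents that add atoms: none
Why: Yamaguchi esterification in which the mixed anhydride of 6 acylates the hindered secondary allylic C10–OH under DMAP catalysis, forming the key ester C–O bond with retention at C10 because only the acyl–oxygen bond is made.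

Step 15
Reactants: 24 tert-butyl 10-{[(9Z)-16-[(tert-butyldimethylsilyl)oxy]hexadec-9-enoyl]oxy}-13-[(tert-butyldimethylsilyl)oxy]-12-[methoxy(methyl)amino]-12-oxocedr-8-en-15-oate
Product: 25 tert-butyl 10-{[(9Z)-16-[(tert-butyldimethylsilyl)oxy]hexadec-9-enoyl]oxy}-13-[(tert-butyldimethylsilyl)oxy]-12-oxocedr-8-en-15-oate
Conditions: Cp2Zr(H)Cl (1.6 equiv), THF, rt, 20 min
Reagents that add atoms: none
Why: Schwartz-type amide reduction in which hydrozirconation of the Weinreb amide carbonyl gives a zirconated hemiaminal that collapses to the aldehyde on work-up, chemoselectively over the esters and the slowly reacting internal Z-alkene and under non-basic conditions that keep the C2 configuration.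

Step 16
Reactants: 25 tert-butyl 10-{[(9Z)-16-[(tert-butyldimethylsilyl)oxy]hexadec-9-enoyl]oxy}-13-[(tert-butyldimethylsilyl)oxy]-12-oxocedr-8-en-15-oate
Product: 26 (1R,2S,5S,6S,7S,10S)-13-hydroxy-10-{[(9Z)-16-hydroxyhexadec-9-enoyl]oxy}-12-oxocedr-8-en-15-oic acid (CNP0148862.1)
Conditions: CF3CO2H/CH2Cl2/H2O (10:10:1), 0 °C → rt; then MeOH, rt
Reagents that add atoms: none
Why: Acidolysis cleaves the tert-butyl ester (through the tert-butyl cation) and both primary silyl ethers in one operation, the allylic ester being safe because the electron-poor enoate disfavours ionization, and no stereocenter is touched.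

**Compound list**
1 | oct-7-yn-1-ol | C#CCCCCCCO | starting material
2 | tert-butyldimethyl(oct-7-yn-1-yloxy)silane | C#CCCCCCCO[Si](C)(C)C(C)(C)C | intermediate
3 | 8-bromooctanoic acid | OC(=O)CCCCCCCBr | starting material
4 | lithium acetylide of 2 (not isolated) | [Li]C#CCCCCCCO[Si](C)(C)C(C)(C)C | intermediate
5 | 16-[(tert-butyldimethylsilyl)oxy]hexadec-9-ynoic acid | OC(=O)CCCCCCCC#CCCCCCCO[Si](C)(C)C(C)(C)C | intermediate
6 | (9Z)-16-[(tert-butyldimethylsilyl)oxy]hexadec-9-enoic acid | OC(=O)CCCCCCC/C=C\CCCCCCO[Si](C)(C)C(C)(C)C | intermediate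
7 | 2-(4-bromo-2-hydroxyphenyl)acetic acid | OC(=O)Cc1ccc(Br)cc1O | starting material
8 | triisopropylsilyl 2-[4-bromo-2-(triisopropylsilyloxy)phenyl]acetate (not isolated) | CC(C)[Si](OC(=O)Cc1ccc(Br)cc1O[Si](C(C)C)(C(C)C)C(C)C)(C(C)C)C(C)C | intermediate
9 | 2-[4-bromo-2-(triisopropylsilyloxy)phenyl]acetic acid | OC(=O)Cc1ccc(Br)cc1O[Si](C(C)C)(C(C)C)C(C)C | intermediate
10 | pent-3-yn-1-ol | CC#CCCO | starting material
11 | 5-iodopent-2-yne | CC#CCCI | intermediate
12 | dilithium enediolate of 9 (not isolated) | [Li]OC(O[Li])=Cc1ccc(Br)cc1O[Si](C(C)C)(C(C)C)C(C)C | intermediate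
13 | (2S)-2-[4-bromo-2-(triisopropylsilyloxy)phenyl]hept-5-ynoic acid | CC#CCC[C@H](C(=O)O)c1ccc(Br)cc1O[Si](C(C)C)(C(C)C)C(C)C | intermediate
14 | (2S)-2-(4-bromo-2-hydroxyphenyl)hept-5-ynoic acid (not isolated) | CC#CCC[C@H](C(=O)O)c1ccc(Br)cc1O | intermediate
15 | 8-bromo-11-oxo-13,15-dinorcedra-5,8-dien-12,10-olide (γ-lactone C12(=O)–O–C10, O-10 syn to C11; C1, C2, C7, C10 as in 26) | CC=1[C@@H]2C(=O)[C@]3([C@@H](O4)C=C2Br)[C@@H](C4=O)CCC=13 | intermediate
16 | 11-tosylhydrazone of 15 (not isolated) | CC=1[C@@H]2C(=NNS(=O)(=O)c5ccc(C)cc5)[C@]3([C@@H](O4)C=C2Br)[C@@H](C4=O)CCC=13 | intermediate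
17 | 8-bromo-13,15-dinorcedra-5,8-dien-12,10-olide | CC=1[C@@H]2C[C@]3([C@@H](O4)C=C2Br)[C@@H](C4=O)CCC=13 | intermediate
18 | tert-butyl 13-norcedra-5,8-dien-12,10-olid-15-oate | CC=1[C@@H]2C[C@]3([C@@H](O4)C=C2C(=O)OC(C)(C)C)[C@@H](C4=O)CCC=13 | intermediate
19 | tert-butyl 13-hydroxycedra-4,8-dien-12,10-olid-15-oate (C13 exo, C14 endo) | C[C@@]1(CO)[C@@H]2C[C@]3([C@@H](O4)C=C2C(=O)OC(C)(C)C)[C@@H](C4=O)CC=C13 | intermediate
20 | tert-butyl 13-hydroxycedr-8-en-12,10-olid-15-oate (H-5 exo, rings A/C trans-fused) | C[C@@]1(CO)[C@@H]2C[C@]3([C@@H](O4)C=C2C(=O)OC(C)(C)C)[C@@H](C4=O)CC[C@@H]13 | intermediate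
21 | tert-butyl 13-[(tert-butyldimethylsilyl)oxy]cedr-8-en-12,10-olid-15-oate | C[C@@]1(CO[Si](C)(C)C(C)(C)C)[C@@H]2C[C@]3([C@@H](O4)C=C2C(=O)OC(C)(C)C)[C@@H](C4=O)CC[C@@H]13 | intermediate
22 | tert-butyl 13-[(tert-butyldimethylsilyl)oxy]-10-hydroxy-12-[methoxy(methyl)amino]-12-oxocedr-8-en-15-oate (10-OH syn to C11) | C[C@@]1(CO[Si](C)(C)C(C)(C)C)[C@@H]2C[C@]3([C@@H](O)C=C2C(=O)OC(C)(C)C)[C@@H](C(=O)N(C)OC)CC[C@@H]13 | intermediate
23 | (9Z)-16-[(tert-butyldimethylsilyl)oxy]hexadec-9-enoic 2,4,6-trichlorobenzoic anhydride (not isolated) | O=C(OC(=O)c1c(Cl)cc(Cl)cc1Cl)CCCCCCC/C=C\CCCCCCO[Si](C)(C)C(C)(C)C | intermediate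
24 | tert-butyl 10-{[(9Z)-16-[(tert-butyldimethylsilyl)oxy]hexadec-9-enoyl]oxy}-13-[(tert-butyldimethylsilyl)oxy]-12-[methoxy(methyl)amino]-12-oxocedr-8-en-15-oate | C[C@@]1(CO[Si](C)(C)C(C)(C)C)[C@@H]2C[C@]3([C@@H](OC(=O)CCCCCCC/C=C\CCCCCCO[Si](C)(C)C(C)(C)C)C=C2C(=O)OC(C)(C)C)[C@@H](C(=O)N(C)OC)CC[C@@H]13 | intermediate
25 | tert-butyl 10-{[(9Z)-16-[(tert-butyldimethylsilyl)oxy]hexadec-9-enoyl]oxy}-13-[(tert-butyldimethylsilyl)oxy]-12-oxocedr-8-en-15-oate | C[C@@]1(CO[Si](C)(C)C(C)(C)C)[C@@H]2C[C@]3([C@@H](OC(=O)CCCCCCC/C=C\CCCCCCO[Si](C)(C)C(C)(C)C)C=C2C(=O)OC(C)(C)C)[C@@H](C=O)CC[C@@H]13 | intermediate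
26 | (1R,2S,5S,6S,7S,10S)-13-hydroxy-10-{[(9Z)-16-hydroxyhexadec-9-enoyl]oxy}-12-oxocedr-8-en-15-oic acid | C[C@@]1(CO)[C@@H]2C[C@]3([C@@H](OC(=O)CCCCCCC/C=C\CCCCCCO)C=C2C(=O)O)[C@@H](C=O)CC[C@@H]13 | target

**Step count and risks**
Total steps: 16. Longest linear sequence: 12 (steps 4 and 6–16, from 7 to 26).

Step 7 (the proposed new cascade). The alkyne may fail to engage the phenoxonium ion, or the vinyl cation may be trapped by solvent. Fallback with known chemistry, from 13 back to 15: the two-carbon partner is changed to an alkene, the established form of the dearomatization/[5+2] cascade, and the ring-A double bond is regenerated afterwards. Hydrozirconation of the 2-alkyne of 13 with excess Cp2Zr(H)Cl (zirconium settles on the methyl-bearing carbon) and N-chlorosuccinimide quench gives (2S,5E)-2-[4-bromo-2-(triisopropylsilyloxy)phenyl]-6-chlorohept-5-enoic acid F1. n-Bu4NF frees (2S,5E)-2-(4-bromo-2-hydroxyphenyl)-6-chlorohept-5-enoic acid F2. PhI(OAc)2 in (CF3)2CHOH then runs the alkene version of the cascade (a chloro-olefin is a classical cation-olefin terminator) to the tertiary chloride 8-bromo-6-chloro-11-oxo-13,15-dinorcedr-8-en-12,10-olide F3 (rings A/C cis-fused, Cl endo). AgOTf/2,6-lutidine removes HCl towards C5 and returns the route at 15.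

Step 10 (ene reaction). Formaldehyde may add at C5 instead of C6, or the Lewis acid may damage the lactone or ester. Fallback from 18 back to 20, replacing both the ene reaction and the hydrogenation by one exo-face hydroboration. BH3·SMe2 adds syn from the face turned to C11 (H to C5, B to C6), and pinacol gives the tertiary boronic ester tert-butyl 6-(4,4,5,5-tetramethyl-1,3,2-dioxaborolan-2-yl)-13-norcedr-8-en-12,10-olid-15-oate F4. Matteson homologation with LiCH2Cl (from ICH2Cl and n-BuLi, −78 °C) inserts C13 with retention to give tert-butyl 13-(4,4,5,5-tetramethyl-1,3,2-dioxaborolan-2-yl)cedr-8-en-12,10-olid-15-oate F5. NaBO3·4H2O oxidation gives 20, so steps 10 and 11 are both bypassed.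

Step 11 (directed hydrogenation). Exo delivery builds the strained trans fusion and may be slow, the lactone carbonyl may direct to the other face, or the enoate may be reduced. Fallback from 19 back to 20, using intramolecular hydroboration instead of hydrogenation. BH3·THF first forms the C13–O–BH2 alkoxyborane, which can reach C4=C5 only from the exo face (B to C4, H to C5); aqueous work-up gives the cyclic boronic hemiester tert-butyl 4,13-(hydroxyboranediyloxy)cedr-8-en-12,10-olid-15-oate F6 (a 2-hydroxy-1,2-oxaborinane bridging C4 and O-13). Exchange with catechol and radical protodeboronation with 4-tert-butylcatechol replace the C4–B bond by C–H and return the route at 20.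

Further compounds
F1 | step 7 | (2S,5E)-2-[4-bromo-2-(triisopropylsilyloxy)phenyl]-6-chlorohept-5-enoic acid | Cl/C(C)=C/CC[C@H](C(=O)O)c1ccc(Br)cc1O[Si](C(C)C)(C(C)C)C(C)C
F2 | step 7 | (2S,5E)-2-(4-bromo-2-hydroxyphenyl)-6-chlorohept-5-enoic acid | Cl/C(C)=C/CC[C@H](C(=O)O)c1ccc(Br)cc1O
F3 | step 7 | 8-bromo-6-chloro-11-oxo-13,15-dinorcedr-8-en-12,10-olide (H-5 endo, Cl endo) | C[C@]1(Cl)[C@@H]2C(=O)[C@]3([C@@H](O4)C=C2Br)[C@@H](C4=O)CC[C@H]13
F4 | step 10 | tert-butyl 6-(4,4,5,5-tetramethyl-1,3,2-dioxaborolan-2-yl)-13-norcedr-8-en-12,10-olid-15-oate (B exo, H-5 exo) | C[C@@]1(B5OC(C)(C)C(C)(C)O5)[C@@H]2C[C@]3([C@@H](O4)C=C2C(=O)OC(C)(C)C)[C@@H](C4=O)CC[C@@H]13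
F5 | step 10 | tert-butyl 13-(4,4,5,5-tetramethyl-1,3,2-dioxaborolan-2-yl)cedr-8-en-12,10-olid-15-oate | C[C@@]1(CB5OC(C)(C)C(C)(C)O5)[C@@H]2C[C@]3([C@@H](O4)C=C2C(=O)OC(C)(C)C)[C@@H](C4=O)CC[C@@H]13
F6 | step 11 | tert-butyl 4,13-(hydroxyboranediyloxy)cedr-8-en-12,10-olid-15-oate (B on C4 exo, H-5 exo) | C[C@@]1(CO5)[C@@H]2C[C@]3([C@@H](O4)C=C2C(=O)OC(C)(C)C)[C@@H](C4=O)C[C@H](B5O)[C@@H]13
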